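**Plan**
- Retrosynthesis: the two ring-A aryl–C(=O) bonds are cut first (each back to an aryl ester beside a C–I bond), then the four ester C–O bonds in two pairs, then the two aryl–CH2 bonds of the methylene bridge.
- Enabling feature: in each ring A the ketone-bearing carbon (C1) lies between the oxygen-bearing carbons C2 and C6, so the ring-B aroyl group can be parked on a neighbouring oxygen as an ester and handed to C1 once C1 is lithiated.
- Forward, ring A: 5-methoxyresorcinol is iodinated between its two oxygens (bis-MOM ether, ortho-lithiation), deprotected and bridged with formaldehyde. Ring B: methyl orsellinate is converted into 4-benzyloxy-2-methoxy-6-methylbenzoyl chloride.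
- Union and endgame: the tetraphenol is acylated in two stages (outer phenols, then inner phenols), both iodides are exchanged for lithium with O→C acyl shift, the two left-over esters are cleaved and the benzyl ethers are hydrogenolysed.
- No ring is formed at any stage; the four benzene rings are purchased and joined in the order bridge, esters, ketones.
- Stereochemistry: the target has no stereocentre and no stereodescriptor (aryl–carbonyl axes taken as freely rotating), so nothing has to be set.

Key step: step 11

Remark on the chemistry: in step 11 either ester flanking C1 may migrate; compound 17 is drawn as the isomer from migration of the more congested bridge-side ester, and any positional isomers would be carried on together because all converge on 18 in step 12.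

Remark on the chemistry: should step 9 give some positional isomers of the diester beside 14, they would be taken into step 10 as well, since every partial ester converges on tetra-ester 15.

**Route**

Step 1
Reactants: 1 5-methoxyresorcinol
Product: 2 1-methoxy-3,5-bis(methoxymethoxy)benzene
Conditions: NaH (2.4 equiv), DMF, 0 °C; MOMCl (2.4 equiv), 0 °C → rt
Reagents that add atoms: chloromethyl methyl ether (MOMCl), COCCl
Why: Williamson-type O-alkylation of both phenoxides with the reactive α-chloro ether installs the two MOM ethers that direct the metalation in step 2.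

Step 2
Reactants: 2 1-methoxy-3,5-bis(methoxymethoxy)benzene
Product: 4 2-iodo-5-methoxy-1,3-bis(methoxymethoxy)benzene, via C2 aryllithium 3 (not isolated)
Conditions: n-BuLi (1.1 equiv), THF, 0 °C, 1 h; I2 (1.2 equiv), THF, −78 °C → rt; aq. Na2S2O3
Reagents that add atoms: iodine, II
Why: Directed ortho-metalation should occur at the C–H between the two chelating OMOM groups (two cooperating directors, each stronger than OMe), and the aryllithium is then trapped by iodine.

Step 3
Reactants: 4 2-iodo-5-methoxy-1,3-bis(methoxymethoxy)benzene
Product: 5 2-iodo-5-methoxybenzene-1,3-diol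
Conditions: HCl (3 M in MeOH), rt
Reagents that add atoms: none
Why: Acid-catalysed acetal methanolysis removes both MOM groups at room temperature, mild enough to leave the electron-rich aryl iodide intact.

Step 4
Reactants: 5 2-iodo-5-methoxybenzene-1,3-diol (two molecules), 6 formaldehyde (as paraformaldehyde)
Product: 8 4,4'-methylenebis(2-iodo-5-methoxybenzene-1,3-diol), via hydroxymethyl phenol 7 (not isolated)
Conditions: 5 (3 equiv), (CH2O)n (1 equiv), 1 M aq. NaOH (3 equiv), 0 °C → rt, Ar; then 1 M HCl; excess 5 recovered
Reagents that add atoms: none
Why: Lederer–Manasse hydroxymethylation at C4 (C2 is blocked by iodine, C4 and C6 are equivalent), followed by quinone-methide formation and capture by a second phenoxide, is the standard way to methylene-bridge phloroglucinol-type rings, and the excess of 5 should hold back chain growth.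

Step 5
Reactants: 9 methyl orsellinate (methyl 2,4-dihydroxy-6-methylbenzoate)
Product: 10 methyl 4-(benzyloxy)-2-hydroxy-6-methylbenzoate
Conditions: BnBr (1.05 equiv), K2CO3, acetone, reflux
Reagents that add atoms: benzyl bromide, BrCc1ccccc1
Why: Williamson etherification should be selective for the 4-OH because the 2-OH is held in a hydrogen bond to the ester carbonyl and is much less nucleophilic.

Step 6
Reactants: 10 methyl 4-(benzyloxy)-2-hydroxy-6-methylbenzoate
Product: 11 methyl 4-(benzyloxy)-2-methoxy-6-methylbenzoate
Conditions: MeI (3 equiv), K2CO3, DMF, 50 °C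
Reagents that add atoms: iodomethane, CI
Why: Williamson O-methylation of the remaining chelated phenol proceeds under slightly forcing conditions in a dipolar aprotic solvent.

Step 7
Reactants: 11 methyl 4-(benzyloxy)-2-methoxy-6-methylbenzoate
Product: 12 4-(benzyloxy)-2-methoxy-6-methylbenzoic acid
Conditions: KOH (excess), DMSO/H2O, 90 °C; then aq. HCl
Reagents that add atoms: potassium hydroxide, [K+].[OH-]
Why: Saponification of the di-ortho-substituted methyl benzoate needs hot, poorly solvated hydroxide but is otherwise routine, and the benzyl and methyl ethers are inert to base.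

Step 8
Reactants: 12 4-(benzyloxy)-2-methoxy-6-methylbenzoic acid
Product: 13 4-(benzyloxy)-2-methoxy-6-methylbenzoyl chloride
Conditions: (COCl)2 (1.5 equiv), DMF (cat.), CH2Cl2, 0 °C → rt; evaporated and used crude
Reagents that add atoms: oxalyl chloride, O=C(Cl)C(Cl)=O
Why: Acid chloride formation through the Vilsmeier-type chloroiminium catalyst works under neutral, cold conditions that spare the benzyl ether.

Step 9
Reactants: 8 4,4'-methylenebis(2-iodo-5-methoxybenzene-1,3-diol), 13 4-(benzyloxy)-2-methoxy-6-methylbenzoyl chloride (two molecules)
Product: 14 methylenebis(3-hydroxy-2-iodo-5-methoxy-4,1-phenylene) bis[4-(benzyloxy)-2-methoxy-6-methylbenzoate] (the diester at the two outer phenols, para to the bridge)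
Conditions: 13 (2.05 equiv, slow addition), Et3N (2.5 equiv), DMAP (0.1 equiv), CH2Cl2, −20 → 0 °C
Reagents that add atoms: none
Why: DMAP-catalysed O-acylation through the N-acylpyridinium should take place first at the two outer phenols, which have only iodine as an ortho neighbour, whereas the inner phenols are flanked by both iodine and the diarylmethane carbon and should be too shielded to meet the bulky 2,6-disubstituted aroyl donor at low temperature.

Step 10
Reactants: 14 the outer diester from step 9, 13 4-(benzyloxy)-2-methoxy-6-methylbenzoyl chloride (two molecules)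
Product: 15 methylenebis(2-iodo-5-methoxybenzene-4,1,3-triyl) tetrakis[4-(benzyloxy)-2-methoxy-6-methylbenzoate]
Conditions: NaH (2.3 equiv), THF, 0 °C; then 13 (2.6 equiv), 0 → 50 °C
Reagents that add atoms: none
Why: O-acylation of the two remaining, doubly ortho-substituted phenols as their sodium phenoxides should succeed because the electron-rich aroyl chloride reacts through a loose, acylium-like transition state that tolerates ortho substituents on both partners, while the 2,6-disubstituted aryl esters already in place resist attack by phenoxide.

Step 11
Reactants: 15 methylenebis(2-iodo-5-methoxybenzene-4,1,3-triyl) tetrakis[4-(benzyloxy)-2-methoxy-6-methylbenzoate]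
Product: 17 methylenebis{2-[4-(benzyloxy)-2-methoxy-6-methylbenzoyl]-3-hydroxy-5-methoxy-4,1-phenylene} bis[4-(benzyloxy)-2-methoxy-6-methylbenzoate], via bis-aryllithium 16 (not isolated)
Conditions: t-BuLi (4.2 equiv), THF, −95 °C, then → −40 °C; AcOH, −78 °C
Reagents that add atoms: none
Why: Iodine–lithium exchange at the C–I carbon of each ring A should be much faster than addition of t-BuLi to the di-ortho-substituted ester carbonyls, and the second equivalent of t-BuLi per iodide consumes the tert-butyl iodide that is formed. Each aryllithium then attacks the carbonyl of an ester on a neighbouring oxygen through a four-membered transition state, and collapse of the tetrahedral alkoxide breaks the aryl O–acyl bond to give the diaryl ketone and a lithium phenoxide. The closest known reaction type is the anionic Fries (1,3 O→C acyl) rearrangement of ortho-haloaryl esters set off by halogen–metal exchange, here carried out twice in one molecule. No ring is closed and no stereocentre is formed. The step needs site selectivity, which the position of iodine fixes at C1, and chemoselectivity against ester attack, lateral metalation of the ring-B methyl groups and benzylic deprotonation, which the low temperature and the intramolecular acyl delivery should secure. Which of the two flanking esters migrates is of no consequence, and the tetra-ortho-substituted ketone beside a phenoxide is shielded from further addition.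

Step 12
Reactants: 17 the bis-benzophenone diester from step 11
Product: 18 methylenebis(2,4-dihydroxy-6-methoxy-3,1-phenylene) bis{[4-(benzyloxy)-2-methoxy-6-methylphenyl]methanone} (the bis-ring-B-O-benzyl ether of the target)
Conditions: KOH (10 equiv), DMSO/H2O (4:1), 25–40 °C, Ar; then 1 M HCl
Reagents that add atoms: none
Why: Saponification of the two left-over aryl esters should be feasible because the leaving group is an acidic ortho-acyl phenoxide, and poorly solvated hydroxide at or below 40 °C keeps the mixture under the temperature at which a ring-A phenoxide could displace the ring-B 2-methoxy group.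

Step 13
Reactants: 18 the bis-ring-B-O-benzyl ether of the target
Product: 19 digriseophene A
Conditions: H2 (1 atm), 10% Pd/C, EtOAc/MeOH, rt
Reagents that add atoms: none
Why: Catalytic hydrogenolysis cleaves the two aryl benzyl ethers, while the hindered, hydrogen-bonded diaryl ketones and the diarylmethane bridge are expected to survive at ambient pressure and temperature.

**Compound list**
1 | 5-methoxyresorcinol (5-methoxybenzene-1,3-diol) | COc1cc(O)cc(O)c1 | starting material
2 | 1-methoxy-3,5-bis(methoxymethoxy)benzene | COCOc1cc(OC)cc(OCOC)c1 | intermediate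
3 | [4-methoxy-2,6-bis(methoxymethoxy)phenyl]lithium | [Li]c1c(OCOC)cc(OC)cc1OCOC | intermediate (not isolated)
4 | 2-iodo-5-methoxy-1,3-bis(methoxymethoxy)benzene | COCOc1cc(OC)cc(OCOC)c1I | intermediate
5 | 2-iodo-5-methoxybenzene-1,3-diol | COc1cc(O)c(I)c(O)c1 | intermediate
6 | formaldehyde (as paraformaldehyde) | C=O | starting material
7 | 4-(hydroxymethyl)-2-iodo-5-methoxybenzene-1,3-diol | COc1cc(O)c(I)c(O)c1CO | intermediate (not isolated)
8 | 4,4'-methylenebis(2-iodo-5-methoxybenzene-1,3-diol) | COc1cc(O)c(I)c(O)c1Cc1c(OC)cc(O)c(I)c1O | intermediate
9 | methyl orsellinate (methyl 2,4-dihydroxy-6-methylbenzoate) | COC(=O)c1c(C)cc(O)cc1O | starting material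
10 | methyl 4-(benzyloxy)-2-hydroxy-6-methylbenzoate | COC(=O)c1c(C)cc(OCc2ccccc2)cc1O | intermediate
11 | methyl 4-(benzyloxy)-2-methoxy-6-methylbenzoate | COC(=O)c1c(C)cc(OCc2ccccc2)cc1OC | intermediate
12 | 4-(benzyloxy)-2-methoxy-6-methylbenzoic acid | OC(=O)c1c(C)cc(OCc2ccccc2)cc1OC | intermediate
13 | 4-(benzyloxy)-2-methoxy-6-methylbenzoyl chloride | ClC(=O)c1c(C)cc(OCc2ccccc2)cc1OC | intermediate
14 | methylenebis(3-hydroxy-2-iodo-5-methoxy-4,1-phenylene) bis[4-(benzyloxy)-2-methoxy-6-methylbenzoate] | COc1cc(OC(=O)c2c(C)cc(OCc3ccccc3)cc2OC)c(I)c(O)c1Cc1c(OC)cc(OC(=O)c2c(C)cc(OCc3ccccc3)cc2OC)c(I)c1O | intermediate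
15 | methylenebis(2-iodo-5-methoxybenzene-4,1,3-triyl) tetrakis[4-(benzyloxy)-2-methoxy-6-methylbenzoate] | COc1cc(OC(=O)c2c(C)cc(OCc3ccccc3)cc2OC)c(I)c(OC(=O)c2c(C)cc(OCc3ccccc3)cc2OC)c1Cc1c(OC)cc(OC(=O)c2c(C)cc(OCc3ccccc3)cc2OC)c(I)c1OC(=O)c1c(C)cc(OCc2ccccc2)cc1OC | intermediate
16 | bis-aryllithium of 15 (both iodines replaced by lithium) | COc1cc(OC(=O)c2c(C)cc(OCc3ccccc3)cc2OC)c([Li])c(OC(=O)c2c(C)cc(OCc3ccccc3)cc2OC)c1Cc1c(OC)cc(OC(=O)c2c(C)cc(OCc3ccccc3)cc2OC)c([Li])c1OC(=O)c1c(C)cc(OCc2ccccc2)cc1OC | intermediate (not isolated)
17 | methylenebis{2-[4-(benzyloxy)-2-methoxy-6-methylbenzoyl]-3-hydroxy-5-methoxy-4,1-phenylene} bis[4-(benzyloxy)-2-methoxy-6-methylbenzoate] | COc1cc(OC(=O)c2c(C)cc(OCc3ccccc3)cc2OC)c(C(=O)c2c(C)cc(OCc3ccccc3)cc2OC)c(O)c1Cc1c(OC)cc(OC(=O)c2c(C)cc(OCc3ccccc3)cc2OC)c(C(=O)c2c(C)cc(OCc3ccccc3)cc2OC)c1O | intermediate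
18 | methylenebis(2,4-dihydroxy-6-methoxy-3,1-phenylene) bis{[4-(benzyloxy)-2-methoxy-6-methylphenyl]methanone} | COc1cc(O)c(C(=O)c2c(C)cc(OCc3ccccc3)cc2OC)c(O)c1Cc1c(OC)cc(O)c(C(=O)c2c(C)cc(OCc3ccccc3)cc2OC)c1O | intermediate
19 | digriseophene A, methylenebis(2,4-dihydroxy-6-methoxy-3,1-phenylene) bis[(4-hydroxy-2-methoxy-6-methylphenyl)methanone] | COc1cc(O)c(C(=O)c2c(C)cc(O)cc2OC)c(O)c1Cc1c(OC)cc(O)c(C(=O)c2c(C)cc(O)cc2OC)c1O | target

**Step count**
Total: 13 steps. Longest linear sequence: 9 steps (steps 1, 2, 3, 4, 9, 10, 11, 12, 13; the ring-B branch, steps 5–8 then 9–13, is equally long).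

**Steps most likely to fail**

1. Step 11. The C1 aryllithium may be quenched by proton transfer from the ortho-methyl group of a neighbouring aroyl ester, or t-BuLi may add to an ester carbonyl before the acyl shift has taken place on both rings, so that one or both aryl–carbonyl bonds fail to form.
Fallback, from 8, returning at 18: the same two bonds would be made intermolecularly by aryllithium addition to an aldehyde and oxidation. Tetraphenol 8 would be converted with NaH and MOMCl in DMF into 4,4'-methylenebis[2-iodo-5-methoxy-1,3-bis(methoxymethoxy)benzene] F1. Acid chloride 13 would be reduced with LiAlH(Ot-Bu)3 in THF at −78 °C to 4-(benzyloxy)-2-methoxy-6-methylbenzaldehyde F2. Double iodine–lithium exchange on F1 (t-BuLi, THF, −78 °C) and addition to F2 should give the bis(diarylcarbinol) tetra-MOM ether F3 as a diastereomer mixture of no consequence. Dess–Martin oxidation would then give the bis-ketone tetra-MOM ether F4, and methanolic HCl would remove the four MOM groups to reach 18.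

2. Step 4. The diarylmethane keeps one free, activated position on each ring and may go on condensing with the formaldehyde-derived quinone methide, so that chain growth to trimers and resin competes with clean two-to-one coupling.
Fallback, from 5, returning at 8: the one-carbon unit would be attached in a separate, controllable step. A Mannich reaction of 5 with aqueous dimethylamine and formaldehyde in ethanol should give the isolable 4-[(dimethylamino)methyl]-2-iodo-5-methoxybenzene-1,3-diol F5. Heating F5 with an excess of 5 in dioxane would release dimethylamine and generate the quinone methide slowly, so that it always meets a large excess of 5 and gives 8.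

3. Step 12. Hydroxide addition to the di-ortho-substituted aroyl carbonyl may be too slow, and on warming a ring-A phenoxide may displace the ring-B 2-methoxy group (xanthone closure) before the esters are gone.
Fallback, from 17, returning directly at 18: the left-over esters would be cleaved reductively with LiAlH4 in THF at −20 to 0 °C, the classical way to remove mesitoate-type esters. The aroyl groups leave as the benzylic alcohol, and the tetra-ortho-substituted ketones, held as chelated aluminium phenoxides, are expected to resist hydride at this temperature. No new intermediate is involved.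

**Further compounds**
F1 | step 11 | 4,4'-methylenebis[2-iodo-5-methoxy-1,3-bis(methoxymethoxy)benzene] | COc1cc(OCOC)c(I)c(OCOC)c1Cc1c(OC)cc(OCOC)c(I)c1OCOC
F2 | step 11 | 4-(benzyloxy)-2-methoxy-6-methylbenzaldehyde | O=Cc1c(C)cc(OCc2ccccc2)cc1OC
F3 | step 11 | bis(diarylcarbinol) tetra-MOM ether (diastereomer mixture, configuration not defined) | COc1cc(OCOC)c(C(O)c2c(C)cc(OCc3ccccc3)cc2OC)c(OCOC)c1Cc1c(OC)cc(OCOC)c(C(O)c2c(C)cc(OCc3ccccc3)cc2OC)c1OCOC
F4 | step 11 | bis-ketone tetra-MOM ether (tetra-O-MOM derivative of 18) | COc1cc(OCOC)c(C(=O)c2c(C)cc(OCc3ccccc3)cc2OC)c(OCOC)c1Cc1c(OC)cc(OCOC)c(C(=O)c2c(C)cc(OCc3ccccc3)cc2OC)c1OCOC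
F5 | step 4 | 4-[(dimethylamino)methyl]-2-iodo-5-methoxybenzene-1,3-diol | COc1cc(O)c(I)c(O)c1CN(C)C
F0 | step 12 | none | none
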